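**Retrosynthetic overview**
- The strategy rests on the unsubstituted benzo ring (C5–C8), fused across the C4a–C8a bond next to N1 of a 2-alkyl-4-oxygenated pyridine ring. This ring maps onto the triple bond of a 4-methoxy-2,3-pyridyne plus a four-carbon diene (furan).
- Target ⇐ iodide O-demethylation of the N-methyl-4-methoxyquinolinium salt ⇐ N-methylation of 4-methoxy-2-pentadecylquinoline ⇐ removal of the oxygen bridge from the 5,8-epoxy-5,8-dihydroquinoline.
- Epoxyquinoline ⇐ [4+2] cycloaddition of furan with 4-methoxy-6-pentadecyl-2,3-pyridyne (forms C4a–C5 and C8–C8a), the pyridyne arising from 3-bromo-2-chloro-4-methoxy-6-pentadecylpyridine by Br–Li exchange and loss of LiCl.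
- Bromochloropyridine ⇐ C3 magnesiation and bromination of 2-chloro-4-methoxy-6-pentadecylpyridine ⇐ iron-catalysed Kumada mono-alkylation of 2,6-dichloro-4-methoxypyridine with the Grignard reagent of 1-bromopentadecane.
- Ring order: the pyridine ring is bought; the carbocycle (ring A) is closed in step 3 and aromatised in step 4.

Key step: step 3

Assumption: the cycloadduct is made and carried on as the racemate; its two bridgehead centres are destroyed in step 4 and the target has no stereocentre.

**Route**

Step 1
Reactants: 1 2,6-dichloro-4-methoxypyridine; 2 1-bromopentadecane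
Product: 4 2-chloro-4-methoxy-6-pentadecylpyridine, via pentadecylmagnesium bromide 3 (not isolated)
Conditions: 2, Mg, THF, 45 °C; then 1 (slight excess), Fe(acac)3 (5 mol%), THF/NMP, 0 °C
Reagents that add atoms: none
Why: Iron-catalysed Kumada coupling, in which the low-valent iron formed from Fe(acac)3 and the Grignard reagent activates the C–Cl bond beside the ring nitrogen within minutes at 0 °C, and mono-alkylation should prevail because the first alkyl group makes the remaining C–Cl bond less electron-poor and 1 is kept in slight excess.

Step 2
Reactants: 4 2-chloro-4-methoxy-6-pentadecylpyridine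
Product: 6 3-bromo-2-chloro-4-methoxy-6-pentadecylpyridine, via arylmagnesium chloride 5 (not isolated)
Conditions: TMPMgCl·LiCl (1.3 equiv), THF, 0 °C → rt; then BrCl2CCCl2Br (1.5 equiv), THF, –30 °C → rt; NH4Cl aq
Reagents that add atoms: 1,2-dibromotetrachloroethane, BrC(Cl)(Cl)C(Cl)(Cl)Br
Why: Directed magnesiation with the Knochel–Hauser amide base, in which the C3–H flanked by chlorine and methoxy is the most acidic and doubly coordinating site and should be removed in preference to C5–H (one directing group) and to the CH2 beside the ring, the arylmagnesium chloride 5 being stable against loss of MgCl2 at these temperatures and then brominated by positive-halogen transfer with loss of tetrachloroethene.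

Step 3
Reactants: 6 3-bromo-2-chloro-4-methoxy-6-pentadecylpyridine; 7 furan
Product: 10 rac-4-methoxy-2-pentadecyl-5,8-dihydro-5,8-epoxyquinoline, via aryllithium 8 (not isolated), via pyridyne 9 (not isolated)
Conditions: furan (20 equiv), THF, –78 °C; t-BuLi (2.0 equiv), dropwise; then slowly –78 °C → rt; NaHCO3 aq work-up
Reagents that add atoms: none
Why: t-BuLi should exchange the C3 bromine far faster than it deprotonates the CH2 beside the ring, lithiates furan or adds to the azine, and the second equivalent destroys the t-BuBr formed, so aryllithium 8 arises in an amine-free medium and on warming loses LiCl from the neighbouring C2 to give 2,3-pyridyne 9. The 4-methoxy group stabilises the strained in-plane π bond inductively without removing its strong dienophilicity, and the excess furan captures 9 in a concerted suprafacial [4+2] cycloaddition; the closest known reaction type is the aryne Diels–Alder reaction of 4-alkoxy-2,3-pyridynes generated by halogen–metal exchange from 3-bromo-2-chloropyridines. The six-membered carbocycle (ring A) is closed by this intermolecular cycloaddition, which forms C4a–C5 and C8–C8a in one step. The bridgehead centres C5 and C8 are held cis by the oxygen bridge, so only one diastereomer is possible, and 10 is racemic because no chiral element is present, which is of no consequence since both centres vanish in step 4. Furan is symmetric, so no regiochemistry arises; the selectivity needed is capture by furan in preference to addition of organolithium species to C2 of the pyridyne, which the exact two equivalents of t-BuLi, the large excess of furan and the slow warming should secure.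

Step 4
Reactants: 10 rac-4-methoxy-2-pentadecyl-5,8-dihydro-5,8-epoxyquinoline
Product: 11 4-methoxy-2-pentadecylquinoline
Conditions: TiCl4 (4 equiv), Zn dust (8 equiv), THF, 0 °C → reflux; then 10, THF, reflux; K2CO3 aq
Reagents that add atoms: none
Why: Low-valent titanium deoxygenation of a 1,4-epoxy-1,4-dihydroarene, in which the oxophilic reduced titanium cleaves the two benzylic-allylic C–O bonds and the oxygen leaves as a titanium oxide, driven by formation of the aromatic quinoline; both stereocentres are removed and the aryl methyl ether should be untouched.

Step 5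
Reactants: 11 4-methoxy-2-pentadecylquinoline
Product: 12 4-methoxy-1-methyl-2-pentadecylquinolin-1-ium trifluoromethanesulfonate
Conditions: MeOTf (1.2 equiv), CH2Cl2, 0 °C → rt; precipitate with Et2O
Reagents that add atoms: methyl trifluoromethanesulfonate, COS(=O)(=O)C(F)(F)F
Why: Menshutkin-type N-alkylation, in which the ring nitrogen is the only nucleophilic site and is made more electron-rich by the 4-methoxy group, while methyl triflate is reactive enough to overcome the hindrance from the C2 chain and the peri C8–H.

Step 6
Reactants: 12 4-methoxy-1-methyl-2-pentadecylquinolin-1-ium trifluoromethanesulfonate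
Product: 13 1-methyl-2-pentadecylquinolin-4(1H)-one
Conditions: NaI (3 equiv), MeCN, reflux
Reagents that add atoms: none
Why: SN2 O-demethylation by iodide, in which the O-methyl carbon of the 4-methoxyquinolinium ion is activated like that of an O-methyl imidate salt and the leaving group is the neutral, vinylogous-amide 4-quinolone, whereas attack at N–CH3 is reversible and unproductive.

**Compound list**
1 | 2,6-dichloro-4-methoxypyridine | COc1cc(Cl)nc(Cl)c1 | starting material
2 | 1-bromopentadecane | CCCCCCCCCCCCCCCBr | starting material
3 | pentadecylmagnesium bromide | CCCCCCCCCCCCCCC[Mg]Br | intermediate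
4 | 2-chloro-4-methoxy-6-pentadecylpyridine | CCCCCCCCCCCCCCCc1cc(OC)cc(Cl)n1 | intermediate
5 | (2-chloro-4-methoxy-6-pentadecylpyridin-3-yl)magnesium chloride (arylmagnesium chloride) | COc1cc(CCCCCCCCCCCCCCC)nc(Cl)c1[Mg]Cl | intermediate
6 | 3-bromo-2-chloro-4-methoxy-6-pentadecylpyridine | COc1cc(CCCCCCCCCCCCCCC)nc(Cl)c1Br | intermediate
7 | furan | c1ccoc1 | starting material
8 | 2-chloro-3-lithio-4-methoxy-6-pentadecylpyridine (aryllithium) | COc1cc(CCCCCCCCCCCCCCC)nc(Cl)c1[Li] | intermediate
9 | 4-methoxy-6-pentadecyl-2,3-pyridyne (2,3-didehydropyridine) | COC1=CC(CCCCCCCCCCCCCCC)=NC#C1 | intermediate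
10 | rac-4-methoxy-2-pentadecyl-5,8-dihydro-5,8-epoxyquinoline (bridgehead hydrogens cis; one enantiomer drawn) | COc1cc(CCCCCCCCCCCCCCC)nc2c1[C@@H]1C=C[C@H]2O1 | intermediate
11 | 4-methoxy-2-pentadecylquinoline | COc1cc(CCCCCCCCCCCCCCC)nc2ccccc12 | intermediate
12 | 4-methoxy-1-methyl-2-pentadecylquinolin-1-ium trifluoromethanesulfonate | COc1cc(CCCCCCCCCCCCCCC)[n+](C)c2ccccc12.[O-]S(=O)(=O)C(F)(F)F | intermediate
13 | 1-methyl-2-pentadecylquinolin-4(1H)-one | CCCCCCCCCCCCCCCc1cc(=O)c2ccccc2n1C | target

**Step count**
Total steps: 6. Longest linear sequence: 6 steps (from 1 or 2 to 13).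

**Steps most likely to fail**

Step 3. Aryllithium 8 may be lost by proton transfer from the CH2 beside the ring, or may add to the pyridyne before furan captures it, and the strained adduct may open under traces of acid. The fallback sets out from 6 and comes back at 11, building ring A by ring-closing metathesis instead of cycloaddition. Twofold Stille allylation of 6 (allylSnBu3, Pd(PPh3)4, LiCl, DMF, 100 °C) should give 2,3-diallyl-4-methoxy-6-pentadecylpyridine F1. Ring-closing metathesis with second-generation Grubbs catalyst in CH2Cl2 at 40 °C, with one equivalent of TsOH to mask the ring nitrogen, should give 4-methoxy-2-pentadecyl-5,8-dihydroquinoline F2. Dehydrogenation with DDQ in toluene should then give 11.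

Step 2. The amide base may metalate the chain CH2 beside the ring or C5 instead of C3, or the magnesiation of this electron-rich pyridine may stay incomplete. The fallback sets out from 1 and comes back at 11, putting in the chain only after ring A is built, so that no alkyl protons are present in either organometallic step and the two ring C–H positions are equivalent.
- 1 is magnesiated at C3 (equivalent to C5) with TMPMgCl·LiCl in THF at 0 °C to (2,6-dichloro-4-methoxypyridin-3-yl)magnesium chloride F3 and brominated with BrCl2CCCl2Br to 3-bromo-2,6-dichloro-4-methoxypyridine F4.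
- t-BuLi (2 equiv) with excess furan in THF, –78 °C → rt, should give 2,6-dichloro-3-lithio-4-methoxypyridine F5, which loses LiCl to 6-chloro-4-methoxy-2,3-pyridyne F6; furan should trap it as rac-2-chloro-4-methoxy-5,8-dihydro-5,8-epoxyquinoline F7.
- TiCl4/Zn in refluxing THF should give 2-chloro-4-methoxyquinoline F8.
- Fe(acac)3-catalysed Kumada coupling of F8 with 3 (THF/NMP, 0 °C) should give 11.

Step 4. The Lewis-acidic titanium and zinc salts may open the oxygen bridge to a quinolinol instead of removing the oxygen atom, and binding of titanium to the ring nitrogen may slow the reduction. The fallback sets out from 10 and comes back at 11. Hydrogenation of the C6–C7 double bond (H2, Pd/C, EtOAc, rt) should give rac-4-methoxy-2-pentadecyl-5,6,7,8-tetrahydro-5,8-epoxyquinoline F9. Acid-catalysed opening of the oxygen bridge with elimination, followed by dehydration of the resulting benzylic alcohol (TsOH, toluene, reflux, water separator; one molecule of water lost overall), should then give 11.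

Further compounds
F1 | step 3 | 2,3-diallyl-4-methoxy-6-pentadecylpyridine | COc1cc(CCCCCCCCCCCCCCC)nc(CC=C)c1CC=C
F2 | step 3 | 4-methoxy-2-pentadecyl-5,8-dihydroquinoline | COc1cc(CCCCCCCCCCCCCCC)nc2c1CC=CC2
F3 | step 2 | (2,6-dichloro-4-methoxypyridin-3-yl)magnesium chloride | COc1cc(Cl)nc(Cl)c1[Mg]Cl
F4 | step 2 | 3-bromo-2,6-dichloro-4-methoxypyridine | COc1cc(Cl)nc(Cl)c1Br
F5 | step 2 | 2,6-dichloro-3-lithio-4-methoxypyridine | COc1cc(Cl)nc(Cl)c1[Li]
F6 | step 2 | 6-chloro-4-methoxy-2,3-pyridyne | COC1=CC(Cl)=NC#C1
F7 | step 2 | rac-2-chloro-4-methoxy-5,8-dihydro-5,8-epoxyquinoline | COc1cc(Cl)nc2c1[C@@H]1C=C[C@H]2O1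
F8 | step 2 | 2-chloro-4-methoxyquinoline | COc1cc(Cl)nc2ccccc12
F9 | step 4 | rac-4-methoxy-2-pentadecyl-5,6,7,8-tetrahydro-5,8-epoxyquinoline | COc1cc(CCCCCCCCCCCCCCC)nc2c1[C@@H]1CC[C@H]2O1
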